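## Retrosynthetic overview

1. Target 14 ⇐ nona-O-benzyl ether 13 by global hydrogenolysis ⇐ α,α-diaryl ketone 12 by Felkin reduction, which sets the carbinol centre.
2. Key disconnection, the interflavan Cα–C-8 bond: 12 ⇐ tertiary carbinol 10 by a stereospecific [1,2]-sigmatropic (semipinacol) aryl shift that opens the pyran ring of the catechin half with inversion at C-2.
3. 10 ⇐ C-8-metallated penta-O-benzyl-(+)-epicatechin (from bromide 7) + (2R)-flavan-3-one 3 (from (+)-catechin).
4. Rings: none is built. Both chromane rings arrive with (+)-catechin and (+)-epicatechin; ring C of the catechin half is opened in the key step, ring C of the epicatechin half is carried through intact.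

Assumption: (+)-epicatechin (ent-epicatechin, 2S,3S) is bought as such; it is a catalogue compound made by C-2 epimerisation of (+)-catechin.

The key step (step 7) and the organocerium addition (step 6) are designed by analogy, not taken from a known case on this system.

## Route

Step 1
Reactants: 1 (+)-catechin
Product: 2 5,7,3',4'-tetra-O-benzyl-(+)-catechin
Conditions: BnBr (4.4 equiv), K2CO3, DMF, −10 °C to rt
Reagents that add atoms: benzyl bromide, BrCc1ccccc1
Why: Williamson etherification in which K2CO3 ionises only the four phenols (the secondary alcohol stays free), and the cold, mild conditions leave C-2 and C-3 untouched.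

Step 2
Reactants: 2 5,7,3',4'-tetra-O-benzyl-(+)-catechin
Product: 3 (2R)-tetra-O-benzyl-flavan-3-one
Conditions: Dess–Martin periodinane (1.5 equiv), wet CH2Cl2, rt; used at once
Reagents that add atoms: none
Why: Dess–Martin oxidation of the secondary alcohol under near-neutral conditions gives the β-tetralone-like ketone without enolising, and so without epimerising, the bought (2R) centre.

Step 3
Reactants: 4 (+)-epicatechin
Product: 5 5,7,3',4'-tetra-O-benzyl-(+)-epicatechin
Conditions: BnBr (4.4 equiv), K2CO3, DMF, −10 °C to rt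
Reagents that add atoms: benzyl bromide, BrCc1ccccc1
Why: Williamson etherification of the four phenols only, as in step 1; no stereocentre is touched.

Step 4
Reactants: 5 5,7,3',4'-tetra-O-benzyl-(+)-epicatechin
Product: 6 3,5,7,3',4'-penta-O-benzyl-(+)-epicatechin
Conditions: NaH, BnBr, DMF, 0 °C to rt
Reagents that add atoms: benzyl bromide, BrCc1ccccc1
Why: Williamson etherification of the remaining secondary alcohol removes the only acidic proton before the organolithium step; with every phenol capped the ring cannot open, so C-2 and C-3 are safe.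

Step 5
Reactants: 6 3,5,7,3',4'-penta-O-benzyl-(+)-epicatechin
Product: 7 8-bromo-3,5,7,3',4'-penta-O-benzyl-(+)-epicatechin
Conditions: NBS (1.05 equiv), CH2Cl2, −78 °C to rt
Reagents that add atoms: N-bromosuccinimide, O=C1CCC(=O)N1Br
Why: Electrophilic aromatic substitution on the most electron-rich ring (ring A); per-benzylated flavan-3-ols take one bromine at C-8 in preference to C-6, which fixes the site of the interflavan bond.

Step 6
Reactants: 7 8-bromo-3,5,7,3',4'-penta-O-benzyl-(+)-epicatechin; 3 (2R)-tetra-O-benzyl-flavan-3-one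
Product: 10 (2R,3S)-3-C-(penta-O-benzyl-epicatechin-8-yl) tertiary carbinol, via 8-lithio flavan 8 (not isolated), via 8-dichlorocerio flavan 9 (not isolated)
Conditions: t-BuLi (2.0 equiv), THF, −78 °C; anhydrous CeCl3 (1.2 equiv), −78 °C; then 3, −78 to −40 °C; aq. NH4Cl
Reagents that add atoms: none
Why: Bromine–lithium exchange and transmetallation give a weakly basic organocerium (Imamoto) that adds 1,2 to the easily enolised ketone, and equatorial attack anti to the 2-aryl group makes the carbinol carbon (3S) with the new aryl trans to the 2-aryl group; this centre becomes the carbonyl carbon in step 7, so a minor C-3 epimer converges on the same ketone.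

Step 7
Reactants: 10 (2R,3S)-3-C-(penta-O-benzyl-epicatechin-8-yl) tertiary carbinol
Product: 12 (3R)-α,α-diaryl ketone bearing a free ortho-phenol, via diethylaluminium alkoxide 11 (not isolated)
Conditions: Et3Al (3 equiv), CH2Cl2, −78 to 0 °C; aq. NH4Cl (neutral work-up); used at once
Reagents that add atoms: none
Why: Suzuki–Tsuchihashi-type semipinacol rearrangement, a suprafacial [1,2]-sigmatropic aryl shift: in the half-chair with both aryl groups equatorial the electron-rich migrating aryl is anti-periplanar to the Lewis-acid-activated C-2–O-1 bond and is pushed by the aluminium alkoxide onto the p-benzyloxybenzylic C-2 from the face opposite the departing ring oxygen, so the pyran opens and the Cα–C-8 bond forms with inversion of the bought (2R) centre to the (R)-diarylmethine.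

Step 8
Reactants: 12 (3R)-α,α-diaryl ketone
Product: 13 (1R,2S)-nona-O-benzyl chalcane-flavan alcohol
Conditions: NaBH4, CeCl3·7H2O, MeOH–THF, −78 to −40 °C
Reagents that add atoms: none
Why: Felkin–Anh-controlled Luche reduction in which hydride attacks anti to the bulky 2,6-dioxygenated chromanyl group on the adjacent (R) centre to give the (2S)-carbinol, while the non-basic medium keeps the acidic α,α-diaryl centre from epimerising.

Step 9
Reactants: 13 (1R,2S)-nona-O-benzyl chalcane-flavan alcohol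
Product: 14 target gambiriin
Conditions: H2 (1 atm), Pd(OH)2/C, THF–MeOH, rt
Reagents that add atoms: none
Why: Hydrogenolysis of the nine benzyl ethers; the chromane C–O bond, the diarylmethine and the non-benzylic carbinol are inert under neutral conditions, so all four stereocentres are kept.

## Compound list

1 | (+)-catechin, (2R,3S)-2-(3,4-dihydroxyphenyl)chromane-3,5,7-triol | O[C@H]1Cc2c(O)cc(O)cc2O[C@@H]1c1ccc(O)c(O)c1 | starting material

2 | 5,7,3',4'-tetra-O-benzyl-(+)-catechin, (2R,3S) | O[C@H]1Cc2c(OCc3ccccc3)cc(OCc3ccccc3)cc2O[C@@H]1c1ccc(OCc2ccccc2)c(OCc2ccccc2)c1 | intermediate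

3 | (2R)-5,7-bis(benzyloxy)-2-[3,4-bis(benzyloxy)phenyl]chroman-3-one | O=C1Cc2c(OCc3ccccc3)cc(OCc3ccccc3)cc2O[C@@H]1c1ccc(OCc2ccccc2)c(OCc2ccccc2)c1 | intermediate

4 | (+)-epicatechin, (2S,3S)-2-(3,4-dihydroxyphenyl)chromane-3,5,7-triol | O[C@H]1Cc2c(O)cc(O)cc2O[C@H]1c1ccc(O)c(O)c1 | starting material

5 | 5,7,3',4'-tetra-O-benzyl-(+)-epicatechin, (2S,3S) | O[C@H]1Cc2c(OCc3ccccc3)cc(OCc3ccccc3)cc2O[C@H]1c1ccc(OCc2ccccc2)c(OCc2ccccc2)c1 | intermediate

6 | 3,5,7,3',4'-penta-O-benzyl-(+)-epicatechin, (2S,3S) | O(Cc1ccccc1)[C@H]1Cc2c(OCc3ccccc3)cc(OCc3ccccc3)cc2O[C@H]1c1ccc(OCc2ccccc2)c(OCc2ccccc2)c1 | intermediate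

7 | 8-bromo-3,5,7,3',4'-penta-O-benzyl-(+)-epicatechin, (2S,3S) | O(Cc1ccccc1)[C@H]1Cc2c(OCc3ccccc3)cc(OCc3ccccc3)c(Br)c2O[C@H]1c1ccc(OCc2ccccc2)c(OCc2ccccc2)c1 | intermediate

8 | 8-lithio-3,5,7,3',4'-penta-O-benzyl-(+)-epicatechin (not isolated) | O(Cc1ccccc1)[C@H]1Cc2c(OCc3ccccc3)cc(OCc3ccccc3)c([Li])c2O[C@H]1c1ccc(OCc2ccccc2)c(OCc2ccccc2)c1 | intermediate

9 | 8-(dichlorocerio)-3,5,7,3',4'-penta-O-benzyl-(+)-epicatechin, ArCeCl2 (not isolated) | O(Cc1ccccc1)[C@H]1Cc2c(OCc3ccccc3)cc(OCc3ccccc3)c([Ce](Cl)Cl)c2O[C@H]1c1ccc(OCc2ccccc2)c(OCc2ccccc2)c1 | intermediate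

10 | (2R,3S)-5,7-bis(benzyloxy)-2-[3,4-bis(benzyloxy)phenyl]-3-{(2S,3S)-3,5,7-tris(benzyloxy)-2-[3,4-bis(benzyloxy)phenyl]chroman-8-yl}chroman-3-ol (new aryl trans to the 2-aryl group) | O[C@]1(c2c(OCc3ccccc3)cc(OCc3ccccc3)c3c2O[C@@H](c2ccc(OCc4ccccc4)c(OCc4ccccc4)c2)[C@@H](OCc2ccccc2)C3)Cc2c(OCc3ccccc3)cc(OCc3ccccc3)cc2O[C@@H]1c1ccc(OCc2ccccc2)c(OCc2ccccc2)c1 | intermediate

11 | O-diethylaluminium alkoxide of 10 (not isolated) | CC[Al](CC)O[C@]1(c2c(OCc3ccccc3)cc(OCc3ccccc3)c3c2O[C@@H](c2ccc(OCc4ccccc4)c(OCc4ccccc4)c2)[C@@H](OCc2ccccc2)C3)Cc2c(OCc3ccccc3)cc(OCc3ccccc3)cc2O[C@@H]1c1ccc(OCc2ccccc2)c(OCc2ccccc2)c1 | intermediate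

12 | (3R)-1-[2,4-bis(benzyloxy)-6-hydroxyphenyl]-3-[3,4-bis(benzyloxy)phenyl]-3-{(2S,3S)-3,5,7-tris(benzyloxy)-2-[3,4-bis(benzyloxy)phenyl]chroman-8-yl}propan-2-one | Oc1cc(OCc2ccccc2)cc(OCc2ccccc2)c1CC(=O)[C@H](c1ccc(OCc2ccccc2)c(OCc2ccccc2)c1)c1c(OCc2ccccc2)cc(OCc2ccccc2)c2c1O[C@@H](c1ccc(OCc3ccccc3)c(OCc3ccccc3)c1)[C@@H](OCc1ccccc1)C2 | intermediate

13 | (1R,2S)-3-[2,4-bis(benzyloxy)-6-hydroxyphenyl]-1-[3,4-bis(benzyloxy)phenyl]-1-{(2S,3S)-3,5,7-tris(benzyloxy)-2-[3,4-bis(benzyloxy)phenyl]chroman-8-yl}propan-2-ol | Oc1cc(OCc2ccccc2)cc(OCc2ccccc2)c1C[C@H](O)[C@H](c1ccc(OCc2ccccc2)c(OCc2ccccc2)c1)c1c(OCc2ccccc2)cc(OCc2ccccc2)c2c1O[C@@H](c1ccc(OCc3ccccc3)c(OCc3ccccc3)c1)[C@@H](OCc1ccccc1)C2 | intermediate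

14 | target gambiriin, (1R,2S)-1-(3,4-dihydroxyphenyl)-1-[(2S,3S)-2-(3,4-dihydroxyphenyl)-3,5,7-trihydroxychroman-8-yl]-3-(2,4,6-trihydroxyphenyl)propan-2-ol | Oc1cc(O)c(C[C@H](O)[C@H](c2ccc(O)c(O)c2)c2c(O)cc(O)c3c2O[C@@H](c2ccc(O)c(O)c2)[C@@H](O)C3)c(O)c1 | target

## Totals and risks

Total step count: 9. Longest linear sequence: 7 steps (4 → 5 → 6 → 7 → 10 → 12 → 13 → 14).

Step 6 (organocerium addition). The hindered 2,6-dialkoxyaryl reagent may enolise 3 or fail to add. The fallback sets out from 1 and 4 and comes back to the route at 14; it drops the ketone detour and keeps the bought carbinol centre. Compound 4 is ketalised on its catechol with Ph2CCl2 and K2CO3 in MeCN to 3',4'-O-diphenylmethylene-(+)-epicatechin F1, whose own pyran ring can then no longer open. Free 1 is heated with an excess of F1 in degassed water–dioxane (about pH 6 to 7, 95 °C). Ring C of 1 opens to the ring-B quinone methide, which is captured at C-8 of F1 in a Friedel–Crafts-type 1,6-addition under Felkin control from the (S)-carbinol. This gives the target mono(diphenylmethylene) ketal F2 after chromatographic removal of the C-6 and Cα isomers. Hydrogenolysis of F2 over Pd(OH)2/C gives 14.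

Step 7 (aryl shift). Ionisation at the tertiary benzylic carbinol carbon (dehydration to flavenes), ethyl or hydride transfer from aluminium, or full ionisation at C-2 with loss of stereospecificity may compete with the concerted migration; the product can also cyclodehydrate to a benzofuran if the work-up turns acidic. The fallback sets out from 10 and comes back at 14; it changes the trigger from a Lewis acid to a quinone methide. Compound 10 is first hydrogenolysed over Pd(OH)2/C to the free nonahydroxy tertiary carbinol F3. Gentle warming of F3 in degassed dilute aqueous NaHCO3 ionises the 4'-phenol, the ring opens to the ring-B quinone methide, and the adjacent electron-rich aryl group migrates to the methide carbon to give the free polyphenolic ketone F4. NaBH4 in MeOH reduces F4 to 14. The Cα configuration from this stepwise variant, and possible C-2 epimerisation of the epicatechin half, would have to be checked.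

Step 8 (ketone reduction). Hydride may add with the opposite facial sense if the 3,4-bis(benzyloxy)phenyl group instead of the chromanyl group acts as the large substituent. The fallback sets out from 12 and comes back at 14; it accepts the wrong carbinol and inverts it. The (1R,2R)-epimeric alcohol F5 is benzylated on its free phenol (BnBr, K2CO3, DMF) to the deca-O-benzyl (2R)-alcohol F6, which also stops the phenol from closing a dihydrobenzofuran in the next step. Mitsunobu inversion with 4-nitrobenzoic acid (PPh3, DIAD, THF) gives the (2S)-4-nitrobenzoate F7. Methanolysis (K2CO3, MeOH–THF) gives the deca-O-benzyl (2S)-alcohol F8, and hydrogenolysis as in step 9 gives 14.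

## Further compounds

F1 | step 6 | 3',4'-O-diphenylmethylene-(+)-epicatechin | O[C@H]1Cc2c(O)cc(O)cc2O[C@H]1c1ccc2OC(c3ccccc3)(c3ccccc3)Oc2c1

F2 | step 6 | target mono(diphenylmethylene) ketal (ketal of 14 on the catechol of the epicatechin half) | Oc1cc(O)c(C[C@H](O)[C@H](c2ccc(O)c(O)c2)c2c(O)cc(O)c3c2O[C@@H](c2ccc4OC(c5ccccc5)(c5ccccc5)Oc4c2)[C@@H](O)C3)c(O)c1

F3 | step 7 | free nonahydroxy tertiary carbinol, (2R,3S)-3-C-[(+)-epicatechin-8-yl]-(+)-catechin | O[C@]1(c2c(O)cc(O)c3c2O[C@@H](c2ccc(O)c(O)c2)[C@@H](O)C3)Cc2c(O)cc(O)cc2O[C@@H]1c1ccc(O)c(O)c1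

F4 | step 7 | free polyphenolic ketone, (3R)-3-(3,4-dihydroxyphenyl)-3-[(+)-epicatechin-8-yl]-1-(2,4,6-trihydroxyphenyl)propan-2-one | Oc1cc(O)c(CC(=O)[C@H](c2ccc(O)c(O)c2)c2c(O)cc(O)c3c2O[C@@H](c2ccc(O)c(O)c2)[C@@H](O)C3)c(O)c1

F5 | step 8 | (1R,2R)-epimeric alcohol (carbinol epimer of 13) | Oc1cc(OCc2ccccc2)cc(OCc2ccccc2)c1C[C@@H](O)[C@H](c1ccc(OCc2ccccc2)c(OCc2ccccc2)c1)c1c(OCc2ccccc2)cc(OCc2ccccc2)c2c1O[C@@H](c1ccc(OCc3ccccc3)c(OCc3ccccc3)c1)[C@@H](OCc1ccccc1)C2

F6 | step 8 | deca-O-benzyl (2R)-alcohol (phenol benzyl ether of F5) | C(c1ccccc1)Oc1cc(OCc2ccccc2)cc(OCc2ccccc2)c1C[C@@H](O)[C@H](c1ccc(OCc2ccccc2)c(OCc2ccccc2)c1)c1c(OCc2ccccc2)cc(OCc2ccccc2)c2c1O[C@@H](c1ccc(OCc3ccccc3)c(OCc3ccccc3)c1)[C@@H](OCc1ccccc1)C2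

F7 | step 8 | (2S)-4-nitrobenzoate (inverted ester of F6) | C(c1ccccc1)Oc1cc(OCc2ccccc2)cc(OCc2ccccc2)c1C[C@H](OC(=O)c1ccc(cc1)[N+](=O)[O-])[C@H](c1ccc(OCc2ccccc2)c(OCc2ccccc2)c1)c1c(OCc2ccccc2)cc(OCc2ccccc2)c2c1O[C@@H](c1ccc(OCc3ccccc3)c(OCc3ccccc3)c1)[C@@H](OCc1ccccc1)C2

F8 | step 8 | deca-O-benzyl (2S)-alcohol (phenol benzyl ether of 13) | C(c1ccccc1)Oc1cc(OCc2ccccc2)cc(OCc2ccccc2)c1C[C@H](O)[C@H](c1ccc(OCc2ccccc2)c(OCc2ccccc2)c1)c1c(OCc2ccccc2)cc(OCc2ccccc2)c2c1O[C@@H](c1ccc(OCc3ccccc3)c(OCc3ccccc3)c1)[C@@H](OCc1ccccc1)C2
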